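The route builds ring A last, from a squarate-derived four-carbon unit and a terminal alkyne that already carries C2, C3, C4 and ring B. The feature exploited is the oxygen pattern of ring A: O1 on C8a and the C6 oxygen are para (the two carbonyls of a quinone), the C7 oxygen sits next to C6, and C4a is para to C7, i.e. a 2-alkoxy-5-alkylbenzoquinone. One thermolysis of a 4-alkynyl-3-benzyloxy-4-hydroxycyclobutenone forms the C8a–C4a bond and ring A with this pattern. The precursor bears the aldol-derived C3/C4 stereocentres, a C4 silyl ether and a C2 chloride that later closes the pyran ring.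

Key step: step 15

Remarks: ArB stands for 2,5-bis(benzyloxy)-3,4-dimethoxyphenyl (protected ring B). Chroman numbering of the target (O1, C2, C3, C4, C4a, C5–C8, C8a) is used for its atoms in every intermediate. Compound 25 is expected as a mixture of epimers at the carbinol carbon of the four-membered ring; that centre disappears in step 15, so the mixture is carried on. The target is the 3,4-trans (3S,4R) isomer, which corresponds to the syn aldol from the (R)-auxiliary.

Step 1
Reactants: 1 2,3-dimethoxyphenol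
Product: 2 2,3-dimethoxy-1,4-benzoquinone
Conditions: (KSO3)2NO, KH2PO4, H2O/acetone, 0 °C → rt
Reagents that add atoms: Fremy's salt (dipotassium nitrosodisulfonate), [O]N(S(=O)(=O)[O-])S(=O)(=O)[O-].[K+].[K+]
Why: Teuber oxidation, in which the nitroxyl radical removes the phenolic hydrogen and a second equivalent delivers oxygen to the unsubstituted para carbon, should give the p-quinone.

Step 2
Reactants: 2 2,3-dimethoxy-1,4-benzoquinone
Product: 4 1,4-bis(benzyloxy)-2,3-dimethoxybenzene, via 2,3-dimethoxyhydroquinone 3 (not isolated)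
Conditions: Na2S2O4, H2O/EtOAc, rt; then BnBr, K2CO3, DMF, 50 °C
Reagents that add atoms: benzyl bromide, BrCc1ccccc1
Why: Dithionite reduction followed by double Williamson etherification should install benzyl ethers, which survive all later steps and leave by neutral hydrogenolysis.

Step 3
Reactants: 4 1,4-bis(benzyloxy)-2,3-dimethoxybenzene
Product: 5 1,4-bis(benzyloxy)-5-bromo-2,3-dimethoxybenzene
Conditions: NBS, MeCN, 0 °C → rt
Reagents that add atoms: N-bromosuccinimide, O=C1CCC(=O)N1Br
Why: Electrophilic aromatic bromination of the tetra-alkoxybenzene can give only one monobromide because the two open ring positions are equivalent by symmetry.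

Step 4
Reactants: 5 1,4-bis(benzyloxy)-5-bromo-2,3-dimethoxybenzene; 6 ethyl bromoacetate
Product: 8 ethyl 2-(ArB)acetate, via (2-ethoxy-2-oxoethyl)zinc bromide 7 (not isolated)
Conditions: Zn dust, TMSCl (cat.), THF, 40 °C; then 5, Pd2(dba)3 (cat.), XPhos (cat.), THF, 65 °C
Reagents that add atoms: none
Why: Zinc insertion gives the Reformatsky reagent, which should couple with the aryl bromide in a Negishi-type α-arylation (oxidative addition to zerovalent palladium, transmetallation, reductive elimination) under conditions that tolerate electron-rich, ortho-substituted bromides.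

Step 5
Reactants: 8 ethyl 2-(ArB)acetate
Product: 9 2-(ArB)acetic acid
Conditions: LiOH, THF/MeOH/H2O, rt; then 1 M HCl
Reagents that add atoms: lithium hydroxide, [Li+].[OH-]
Why: Ester saponification should proceed without affecting the aryl benzyl or methyl ethers.

Step 6
Reactants: 9 2-(ArB)acetic acid; 10 (R)-4-benzyl-2-oxazolidinone
Product: 12 (4R)-4-benzyl-3-[2-(ArB)acetyl]-1,3-oxazolidin-2-one, via pivalic mixed anhydride 11 (not isolated)
Conditions: t-BuCOCl, Et3N, THF, −20 °C; then 10, LiCl, −20 °C → rt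
Reagents that add atoms: none
Why: N-acylation through the mixed pivalic anhydride should occur at the unhindered arylacetyl carbonyl, with LiCl/Et3N activating the carbamate N–H.

Step 7
Reactants: 12 (4R)-4-benzyl-3-[2-(ArB)acetyl]-1,3-oxazolidin-2-one; 13 3-(trimethylsilyl)propynal
Product: 15 (4R)-4-benzyl-3-[(2R,3R)-2-(ArB)-3-hydroxy-5-(trimethylsilyl)pent-4-ynoyl]-1,3-oxazolidin-2-one, via Z-boron enolate 14 (not isolated)
Conditions: Bu2BOTf, i-Pr2NEt, CH2Cl2, −78 → 0 °C; then 13, −78 → 0 °C; pH 7 buffer, MeOH, H2O2, 0 °C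
Reagents that add atoms: none
Why: In this Evans syn-aldol the Z-boron enolate reacts through a closed Zimmerman–Traxler chair with the auxiliary's benzyl group shielding one enolate face, so the (R)-oxazolidinone should set both new centres (future C3 and C4) as the 2R,3R syn adduct.

Step 8
Reactants: 15 the syn-aldol adduct
Product: 16 (4R)-4-benzyl-3-[(2R,3R)-2-(ArB)-3-[(tert-butyldimethylsilyl)oxy]-5-(trimethylsilyl)pent-4-ynoyl]-1,3-oxazolidin-2-one
Conditions: TBSOTf, 2,6-lutidine, CH2Cl2, −78 → 0 °C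
Reagents that add atoms: tert-butyldimethylsilyl triflate, CC(C)(C)[Si](C)(C)OS(=O)(=O)C(F)(F)F
Why: O-silylation with a silyl triflate and a hindered weak base is fast at low temperature and should avoid retro-aldol cleavage or epimerisation of the benzylic α-centre.

Step 9
Reactants: 16 the silylated aldol adduct
Product: 17 (2S,3R)-2-(ArB)-3-[(tert-butyldimethylsilyl)oxy]-5-(trimethylsilyl)pent-4-yn-1-ol
Conditions: LiBH4, MeOH (1 equiv), THF, 0 °C → rt
Reagents that add atoms: none
Why: Reductive cleavage of the N-acyl oxazolidinone by borohydride at the exocyclic carbonyl should release the primary alcohol (future C2) and the auxiliary without touching either stereocentre.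

Step 10
Reactants: 17 the primary alcohol
Product: 18 (3R,4R)-4-(ArB)-3-[(tert-butyldimethylsilyl)oxy]-5-chloro-1-(trimethylsilyl)pent-1-yne
Conditions: PPh3, CCl4, CH2Cl2, 40 °C
Reagents that add atoms: carbon tetrachloride, ClC(Cl)(Cl)Cl
Why: Appel chlorination converts the primary alcohol through its alkoxyphosphonium salt by SN2 attack of chloride under neutral conditions, which the silyl ether and silylalkyne should tolerate.

Step 11
Reactants: 18 the silylalkyne chloride
Product: 19 (3R,4R)-4-(ArB)-3-[(tert-butyldimethylsilyl)oxy]-5-chloropent-1-yne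
Conditions: K2CO3 (cat.), MeOH/THF, rt
Reagents that add atoms: none
Why: Methanolysis of the alkynyl C–Si bond by catalytic methoxide is selective, leaving the O-silyl ether and the primary chloride intact.

Step 12
Reactants: 20 squaric acid
Product: 21 dibenzyl squarate (3,4-bis(benzyloxy)cyclobut-3-ene-1,2-dione)
Conditions: BnOH, toluene, reflux, Dean–Stark
Reagents that add atoms: benzyl alcohol, OCc1ccccc1
Why: Squaric acid is acidic enough to catalyse its own double esterification once water is removed azeotropically.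

Step 13
Reactants: 21 dibenzyl squarate
Product: 23 3-(benzyloxy)cyclobut-3-ene-1,2-dione, via 2,3-bis(benzyloxy)-4-hydroxycyclobutenone 22 (not isolated)
Conditions: LiAlH(OtBu)3, THF, −78 °C; 1 M HCl quench; then 12 M HCl (cat.), CH2Cl2, rt
Reagents that add atoms: none
Why: One hydride adds 1,2 to a squarate carbonyl, and acid then ionises the allylic hydroxyl so that the oxocarbenium ion takes up water and loses benzyl alcohol, transposing the carbonyl to give the semisquarate.

Step 14
Reactants: 19 the terminal alkyne; 23 3-(benzyloxy)cyclobut-3-ene-1,2-dione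
Product: 25 3-(benzyloxy)-4-[(3R,4R)-4-(ArB)-3-[(tert-butyldimethylsilyl)oxy]-5-chloropent-1-yn-1-yl]-4-hydroxycyclobut-2-en-1-one (both ring-carbinol epimers), via lithium acetylide 24 (not isolated)
Conditions: n-BuLi, THF, −78 °C; then add to 23, THF, −78 °C; NH4Cl (aq), −78 °C
Reagents that add atoms: none
Why: 1,2-Addition of the acetylide should occur at the ketone-type carbonyl attached to the benzyloxy-bearing carbon, since the other carbonyl is a deactivated vinylogous ester, and at −78 °C the chloride and benzylic centre should be untouched.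

Step 15
Reactants: 25 the 4-alkynyl-4-hydroxycyclobutenone
Product: 27 2-(benzyloxy)-5-[(1R,2R)-2-(ArB)-1-[(tert-butyldimethylsilyl)oxy]-3-chloropropyl]cyclohexa-2,5-diene-1,4-dione, via alkynyl ketene 26 (not isolated)
Conditions: toluene (degassed, 0.01 M), 110 °C
Reagents that add atoms: none
Why: Heating opens the cyclobutenone by 4π-conrotatory electrocyclic ring opening with the hydroxyl rotating outward, which places the alkyne cis to the ketene in 26. The ketene carbon (future C8a) then bonds to the remote alkyne carbon (future C4a) in a 6-endo-dig closure that builds ring A as a diradical, and transfer of the hydroxyl hydrogen to the ring-carbon radical (C5) gives quinone 27; this is the Moore rearrangement of 4-alkynyl-4-hydroxycyclobutenones. No stereocentre is formed, and C3 and C4 should be unaffected because the medium is neutral and neither centre is part of the reacting π system. The step needs six-ring over five-ring closure, which the sp3 carbon on the alkyne terminus (no radical-stabilising aryl, silyl or alkoxy group) favours. It also needs the chain para to the benzyloxy group, which is already fixed in 25 by the carbinol carbon lying next to C–OBn. High dilution in degassed solvent limits intermolecular trapping of the diradical.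

Step 16
Reactants: 27 the quinone
Product: 29 (3S,4R)-7-(benzyloxy)-3-(ArB)-4-[(tert-butyldimethylsilyl)oxy]chroman-6-ol, via hydroquinone 28 (not isolated)
Conditions: Na2S2O4, H2O/EtOAc, rt; then K2CO3, NaI (cat.), DMF (degassed), 50 °C
Reagents that add atoms: none
Why: Dithionite reduction frees two phenols, of which only the C8a phenoxide can reach C2, so a 6-exo-tet Williamson closure should form O1–C2 and leave the C6 hydroxyl free.

Step 17
Reactants: 29 the chroman-6-ol
Product: 30 (3S,4R)-7-(benzyloxy)-3-(ArB)-4-[(tert-butyldimethylsilyl)oxy]-6-methoxychromane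
Conditions: MeI, K2CO3, acetone, rt
Reagents that add atoms: iodomethane, CI
Why: Williamson methylation of the only free phenol should install the C6 methoxy group.

Step 18
Reactants: 30 the silyl-protected chromane
Product: 31 (3S,4R)-7-(benzyloxy)-3-(ArB)-6-methoxychroman-4-ol
Conditions: TBAF, THF, 0 °C → rt
Reagents that add atoms: none
Why: Fluoride-mediated desilylation is basic, which avoids acid ionisation of the electron-rich benzylic C4–O bond.

Step 19
Reactants: 31 the tribenzyl chroman-4-ol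
Product: 32 (3S,4R)-3-(2,5-dihydroxy-3,4-dimethoxyphenyl)-6-methoxychromane-4,7-diol (CNP0163454.1)
Conditions: H2 (1 atm), 10% Pd/C, EtOAc/EtOH, rt
Reagents that add atoms: none
Why: Catalytic hydrogenolysis should cleave the three aryl benzyl ethers under neutral conditions faster than the benzylic C4–OH bond, and the air-sensitive product needs only filtration under inert gas.

Compound list
1 | 2,3-dimethoxyphenol | COc1cccc(O)c1OC | starting material
2 | 2,3-dimethoxy-1,4-benzoquinone | COC1=C(OC)C(=O)C=CC1=O | intermediate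
3 | 2,3-dimethoxybenzene-1,4-diol (formed in the flask) | COc1c(O)ccc(O)c1OC | intermediate
4 | 1,4-bis(benzyloxy)-2,3-dimethoxybenzene | COc1c(OCc2ccccc2)ccc(OCc2ccccc2)c1OC | intermediate
5 | 1,4-bis(benzyloxy)-5-bromo-2,3-dimethoxybenzene | COc1c(OCc2ccccc2)cc(Br)c(OCc2ccccc2)c1OC | intermediate
6 | ethyl bromoacetate | CCOC(=O)CBr | starting material
7 | (2-ethoxy-2-oxoethyl)zinc bromide (formed in the flask) | CCOC(=O)C[Zn]Br | intermediate
8 | ethyl 2-[2,5-bis(benzyloxy)-3,4-dimethoxyphenyl]acetate | CCOC(=O)Cc1cc(OCc2ccccc2)c(OC)c(OC)c1OCc1ccccc1 | intermediate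
9 | 2-[2,5-bis(benzyloxy)-3,4-dimethoxyphenyl]acetic acid | OC(=O)Cc1cc(OCc2ccccc2)c(OC)c(OC)c1OCc1ccccc1 | intermediate
10 | (R)-4-benzyl-2-oxazolidinone | O=C1N[C@H](Cc2ccccc2)CO1 | starting material
11 | 2-(ArB)acetic pivalic anhydride (formed in the flask) | CC(C)(C)C(=O)OC(=O)Cc1cc(OCc2ccccc2)c(OC)c(OC)c1OCc1ccccc1 | intermediate
12 | (4R)-4-benzyl-3-[2-(ArB)acetyl]-1,3-oxazolidin-2-one | O=C(Cc1cc(OCc2ccccc2)c(OC)c(OC)c1OCc1ccccc1)N1C(=O)OC[C@H]1Cc1ccccc1 | intermediate
13 | 3-(trimethylsilyl)propynal | C[Si](C)(C)C#CC=O | starting material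
14 | (Z)-dibutylboron enolate of 12 (formed in the flask) | CCCCB(CCCC)O/C(=C\c1cc(OCc2ccccc2)c(OC)c(OC)c1OCc1ccccc1)N1C(=O)OC[C@H]1Cc1ccccc1 | intermediate
15 | (4R)-4-benzyl-3-[(2R,3R)-2-(ArB)-3-hydroxy-5-(trimethylsilyl)pent-4-ynoyl]-1,3-oxazolidin-2-one | C[Si](C)(C)C#C[C@H](O)[C@@H](c1cc(OCc2ccccc2)c(OC)c(OC)c1OCc1ccccc1)C(=O)N1C(=O)OC[C@H]1Cc1ccccc1 | intermediate
16 | (4R)-4-benzyl-3-[(2R,3R)-2-(ArB)-3-[(tert-butyldimethylsilyl)oxy]-5-(trimethylsilyl)pent-4-ynoyl]-1,3-oxazolidin-2-one | C[Si](C)(C)C#C[C@H](O[Si](C)(C)C(C)(C)C)[C@@H](c1cc(OCc2ccccc2)c(OC)c(OC)c1OCc1ccccc1)C(=O)N1C(=O)OC[C@H]1Cc1ccccc1 | intermediate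
17 | (2S,3R)-2-(ArB)-3-[(tert-butyldimethylsilyl)oxy]-5-(trimethylsilyl)pent-4-yn-1-ol | C[Si](C)(C)C#C[C@H](O[Si](C)(C)C(C)(C)C)[C@@H](c1cc(OCc2ccccc2)c(OC)c(OC)c1OCc1ccccc1)CO | intermediate
18 | (3R,4R)-4-(ArB)-3-[(tert-butyldimethylsilyl)oxy]-5-chloro-1-(trimethylsilyl)pent-1-yne | C[Si](C)(C)C#C[C@H](O[Si](C)(C)C(C)(C)C)[C@@H](c1cc(OCc2ccccc2)c(OC)c(OC)c1OCc1ccccc1)CCl | intermediate
19 | (3R,4R)-4-(ArB)-3-[(tert-butyldimethylsilyl)oxy]-5-chloropent-1-yne | C#C[C@H](O[Si](C)(C)C(C)(C)C)[C@@H](c1cc(OCc2ccccc2)c(OC)c(OC)c1OCc1ccccc1)CCl | intermediate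
20 | squaric acid | O=C1C(O)=C(O)C1=O | starting material
21 | dibenzyl squarate | O=C1C(=O)C(OCc2ccccc2)=C1OCc1ccccc1 | intermediate
22 | 2,3-bis(benzyloxy)-4-hydroxycyclobut-2-en-1-one, racemic (formed in the flask) | O=C1C(OCc2ccccc2)=C(OCc2ccccc2)C1O | intermediate
23 | 3-(benzyloxy)cyclobut-3-ene-1,2-dione | O=C1C=C(OCc2ccccc2)C1=O | intermediate
24 | lithium acetylide of 19 (formed in the flask) | [Li]C#C[C@H](O[Si](C)(C)C(C)(C)C)[C@@H](c1cc(OCc2ccccc2)c(OC)c(OC)c1OCc1ccccc1)CCl | intermediate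
25 | 3-(benzyloxy)-4-[(3R,4R)-4-(ArB)-3-[(tert-butyldimethylsilyl)oxy]-5-chloropent-1-yn-1-yl]-4-hydroxycyclobut-2-en-1-one, both epimers at the ring carbinol carbon | O=C1C=C(OCc2ccccc2)C1(O)C#C[C@H](O[Si](C)(C)C(C)(C)C)[C@@H](c1cc(OCc2ccccc2)c(OC)c(OC)c1OCc1ccccc1)CCl | intermediate
26 | ring-opened alkynyl ketene of 25, hydroxyl anti and alkyne syn to the ketenyl group (formed in the flask) | O=C=C/C(OCc1ccccc1)=C(/O)C#C[C@H](O[Si](C)(C)C(C)(C)C)[C@@H](c1cc(OCc2ccccc2)c(OC)c(OC)c1OCc1ccccc1)CCl | intermediate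
27 | 2-(benzyloxy)-5-[(1R,2R)-2-(ArB)-1-[(tert-butyldimethylsilyl)oxy]-3-chloropropyl]cyclohexa-2,5-diene-1,4-dione | O=C1C=C(OCc2ccccc2)C(=O)C=C1[C@H](O[Si](C)(C)C(C)(C)C)[C@@H](c1cc(OCc2ccccc2)c(OC)c(OC)c1OCc1ccccc1)CCl | intermediate
28 | 2-(benzyloxy)-5-[(1R,2R)-2-(ArB)-1-[(tert-butyldimethylsilyl)oxy]-3-chloropropyl]benzene-1,4-diol (formed in the flask) | Oc1cc(OCc2ccccc2)c(O)cc1[C@H](O[Si](C)(C)C(C)(C)C)[C@@H](c1cc(OCc2ccccc2)c(OC)c(OC)c1OCc1ccccc1)CCl | intermediate
29 | (3S,4R)-7-(benzyloxy)-3-(ArB)-4-[(tert-butyldimethylsilyl)oxy]chroman-6-ol | Oc1cc2c(cc1OCc1ccccc1)OC[C@H](c1cc(OCc3ccccc3)c(OC)c(OC)c1OCc1ccccc1)[C@H]2O[Si](C)(C)C(C)(C)C | intermediate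
30 | (3S,4R)-7-(benzyloxy)-3-(ArB)-4-[(tert-butyldimethylsilyl)oxy]-6-methoxychromane | COc1cc2c(cc1OCc1ccccc1)OC[C@H](c1cc(OCc3ccccc3)c(OC)c(OC)c1OCc1ccccc1)[C@H]2O[Si](C)(C)C(C)(C)C | intermediate
31 | (3S,4R)-7-(benzyloxy)-3-(ArB)-6-methoxychroman-4-ol | COc1cc2c(cc1OCc1ccccc1)OC[C@H](c1cc(OCc3ccccc3)c(OC)c(OC)c1OCc1ccccc1)[C@H]2O | intermediate
32 | (3S,4R)-3-(2,5-dihydroxy-3,4-dimethoxyphenyl)-6-methoxychromane-4,7-diol | COc1cc2c(cc1O)OC[C@H](c1cc(O)c(OC)c(OC)c1O)[C@H]2O | target

Total step count: 19. Longest linear sequence: 17 steps (steps 1–11, then 14–19); the semisquarate branch (steps 12–13) joins at step 14.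

Steps most likely to fail

1. Step 15 (key step). The ketene may close onto the near alkyne carbon to give a five-membered alkylidene cyclopentenedione, or the ring-carbon radical may abstract hydrogen from the side chain (C2–H or the silyl methyls) before the hydroxyl hydrogen arrives. The fallback is the alkenyl variant of the same ring expansion, which closes by a 6π-electrocyclisation and involves no diradical. It sets out from alkyne 19. Hydrozirconation with Cp2Zr(H)Cl in THF and iodinolysis should give tert-butyl{[(1E,3R,4R)-4-(ArB)-5-chloro-1-iodopent-1-en-3-yl]oxy}dimethylsilane F1. Iodine–lithium exchange (t-BuLi, Et2O, −78 °C) and addition to semisquarate 23 should give 3-(benzyloxy)-4-[(1E,3S,4R)-4-(ArB)-3-[(tert-butyldimethylsilyl)oxy]-5-chloropent-1-en-1-yl]-4-hydroxycyclobut-2-en-1-one F2. Heating F2 in degassed toluene at 110 °C should open it to the dienylketene, which closes and tautomerises to hydroquinone 28, where the fallback rejoins the route; 28 is closed with K2CO3 as in step 16 to give 29.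

2. Step 14. The acetylide may attack the vinylogous-ester carbonyl or add in conjugate fashion to the unsubstituted ring carbon, or the base may cause loss of HCl from the chain. The fallback abandons the ring synthesis and buys ring A; it sets out from imide 12. Bromination of commercial 4-(benzyloxy)-3-methoxybenzaldehyde (Br2, NaOAc, AcOH), para to the methoxy group, should give 4-(benzyloxy)-2-bromo-5-methoxybenzaldehyde F3. Evans syn-aldol of 12 with F3 (Bu2BOTf, i-Pr2NEt, CH2Cl2) should give (4R)-4-benzyl-3-[(2R,3R)-2-(ArB)-3-[4-(benzyloxy)-2-bromo-5-methoxyphenyl]-3-hydroxypropanoyl]-1,3-oxazolidin-2-one F4. Silylation (TBSOTf, 2,6-lutidine) should give (4R)-4-benzyl-3-[(2R,3R)-2-(ArB)-3-[4-(benzyloxy)-2-bromo-5-methoxyphenyl]-3-[(tert-butyldimethylsilyl)oxy]propanoyl]-1,3-oxazolidin-2-one F5. LiBH4 reduction should give (2S,3R)-2-(ArB)-3-[4-(benzyloxy)-2-bromo-5-methoxyphenyl]-3-[(tert-butyldimethylsilyl)oxy]propan-1-ol F6. Intramolecular palladium-catalysed aryl ether formation (Pd(OAc)2, 2-(di-tert-butylphosphino)-1,1'-binaphthyl, Cs2CO3, toluene, 80 °C) between the primary alcohol and the aryl bromide should form the O1–C8a bond and rejoin the route at 30.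

3. Step 19. Hydrogenolytic cleavage of the electron-rich benzylic C4–O bond may compete with O-debenzylation and give the 4-deoxy isoflavan. The fallback reverses the last two deprotections and sets out from 30. Hydrogenolysis (H2, Pd/C, EtOAc) with the bulky silyl ether still on C4 should give (3S,4R)-4-[(tert-butyldimethylsilyl)oxy]-3-(2,5-dihydroxy-3,4-dimethoxyphenyl)-6-methoxychroman-7-ol F7. Desilylation with TBAF buffered with AcOH in degassed THF should then give target 32.

Further compounds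
F1 | step 15 | tert-butyl{[(1E,3R,4R)-4-(ArB)-5-chloro-1-iodopent-1-en-3-yl]oxy}dimethylsilane | I/C=C/[C@H](O[Si](C)(C)C(C)(C)C)[C@@H](c1cc(OCc2ccccc2)c(OC)c(OC)c1OCc1ccccc1)CCl
F2 | step 15 | 3-(benzyloxy)-4-[(1E,3S,4R)-4-(ArB)-3-[(tert-butyldimethylsilyl)oxy]-5-chloropent-1-en-1-yl]-4-hydroxycyclobut-2-en-1-one | O=C1C=C(OCc2ccccc2)C1(O)/C=C/[C@H](O[Si](C)(C)C(C)(C)C)[C@@H](c1cc(OCc2ccccc2)c(OC)c(OC)c1OCc1ccccc1)CCl
F3 | step 14 | 4-(benzyloxy)-2-bromo-5-methoxybenzaldehyde | COc1cc(C=O)c(Br)cc1OCc1ccccc1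
F4 | step 14 | (4R)-4-benzyl-3-[(2R,3R)-2-(ArB)-3-[4-(benzyloxy)-2-bromo-5-methoxyphenyl]-3-hydroxypropanoyl]-1,3-oxazolidin-2-one | COc1cc(c(Br)cc1OCc1ccccc1)[C@H](O)[C@@H](c1cc(OCc2ccccc2)c(OC)c(OC)c1OCc1ccccc1)C(=O)N1C(=O)OC[C@H]1Cc1ccccc1
F5 | step 14 | (4R)-4-benzyl-3-[(2R,3R)-2-(ArB)-3-[4-(benzyloxy)-2-bromo-5-methoxyphenyl]-3-[(tert-butyldimethylsilyl)oxy]propanoyl]-1,3-oxazolidin-2-one | COc1cc(c(Br)cc1OCc1ccccc1)[C@H](O[Si](C)(C)C(C)(C)C)[C@@H](c1cc(OCc2ccccc2)c(OC)c(OC)c1OCc1ccccc1)C(=O)N1C(=O)OC[C@H]1Cc1ccccc1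
F6 | step 14 | (2S,3R)-2-(ArB)-3-[4-(benzyloxy)-2-bromo-5-methoxyphenyl]-3-[(tert-butyldimethylsilyl)oxy]propan-1-ol | COc1cc(c(Br)cc1OCc1ccccc1)[C@H](O[Si](C)(C)C(C)(C)C)[C@@H](c1cc(OCc2ccccc2)c(OC)c(OC)c1OCc1ccccc1)CO
F7 | step 19 | (3S,4R)-4-[(tert-butyldimethylsilyl)oxy]-3-(2,5-dihydroxy-3,4-dimethoxyphenyl)-6-methoxychroman-7-ol | COc1cc2c(cc1O)OC[C@H](c1cc(O)c(OC)c(OC)c1O)[C@H]2O[Si](C)(C)C(C)(C)C
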